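(The data were computed for an exercise, noise included.)

A catalyst that takes more of the left-handed substrate cannot, by taking it, lift the left-handed substrate back towards the right-handed one. Yet in the blue run the gap between them fell from 4.4 percentage points at 10.0 min to 1.5 points at 40.0 min.

all flasks: left-handed substrate 0.72 M; right-handed substrate 0.72 M; free catalyst 5 mol%; precatalyst 2 mol%

| run | partner | remark | time |
|---|---|---|---|
| blue | 3.5 equiv | run made earlier |  |
| flask | 2.50 equiv |  | 1.0 h |

- blue (time / min: left-handed substrate / %, right-handed substrate / %): 5.00: 41.2, 44.8; 10.0: 39.2, 43.6; 15.0: 38.5, 41.4; 20.0: 38.0, 41.0; 25.0: 37.8, 40.3; 30.0: 37.5, 39.5; 40.0: 37.7, 39.2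

(readings scatter by 0.3 percentage points)

- free catalyst is single-handed; left-handed substrate and right-handed substrate are mirror images of each other, charged as a racemate, each of them at the stated concentration
- an excess is the difference of the two amounts in percent of their sum
- an excess is below zero if the other one leads

* part of the left-handed substrate and right-handed substrate charged together that has reacted at 1.0 h
* excess of left-handed product over right-handed product in the product at 1.0 h
* excess of right-handed substrate over left-handed substrate among what is left of the two at 1.0 h

So I supposed that substrate passes between the hands while product keeps its hand, and I bracketed the product excess. The gap at 10.0 min, divided by what had reacted, gives a floor of 25.6%, since part of that gap had already decayed. Between the two readings the gap decayed at 0.0359 min⁻¹. Had all the product formed at the very start, the gap would have aged the full 10.0 min, and the ceiling is 36.6%. But 81.4% of that product already stood at 5.00 min, so I gave the gap an age of about 5.00 min. That yields 30.6% as my reading of the first-turnover excess, the product excess laid down while the substrates stand nearly even. It corresponds to a selectivity factor of 1.88. Both hands meet the same partner and catalyst, so I carried this value to the flask at 1.0 h.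

The forecast gave c 19%, eP 4.2% (range 1% to 9%, beneath my floor) and eS 1%, reading a “reversible reaction heading to an equilibrium”.

The flask gave c 22.2%, eP 31.0% and eS 0.523%.

    partner + free catalyst + left-handed substrate → free catalyst + left-handed product (k = 0.0200 M⁻² s⁻¹)
    partner + free catalyst + right-handed substrate → free catalyst + right-handed product (k = 0.0100 M⁻² s⁻¹)
    left-handed substrate + racemization catalyst ⇌ right-handed substrate + racemization catalyst, rate k3*[racemization catalyst]*[left-handed substrate] forward; the back reaction follows from the equilibrium constant (k = 0.0830 M⁻¹ s⁻¹)
    partner + precatalyst → racemization catalyst + spent reagent (k = 0.00150 M⁻¹ s⁻¹)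
    2 partner → homo dimer (k = 0.00290 M⁻¹ s⁻¹)

The flask's eP lies inside my bracket, 0.40 points above my reading of the first-turnover excess, a reading that carries the scatter of the blue run. In the flask the product excess stood at 31.5% at 0.100 h and 30.9% at 0.500 h, while the substrate excess fell from 3.96% to 2.20% over the same interval.

In the neighbour flask with 1.2 mol% of free catalyst, my reading of the first-turnover excess gives a product excess near 30.6%. That flask computes to 32.7%, with a substrate excess of 0.178%.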